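**Assumptions (one line each):**
- The target has no stereocentres, so "single enantiomer" reduces to the (E)-alkene.
- Methyl 3-hydroxy-5-methoxybenzoate is taken as commercially available.
- Cross-metathesis gives E:Z of about 8:1, and the E isomer is isolated by AgNO₃–silica chromatography.

## Retrosynthesis
1. Remove the phenol MOM groups (last step). The free OH at C5 of ring 1 and the two OH groups of ring 2 are masked as MOM ethers, and the ring-1 OMe is kept as is.
2. Disconnect the (E)-CH=CH by cross-metathesis of two terminal alkenes: Ar-(CH₂)₇-CH=CH₂ (**6**) and Ar′-(CH₂)₅-CH=CH₂ (**12**).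
3. Disconnect each ArCH₂–CH₂ bond by Cu-catalysed Kumada coupling of a benzylic bromide with an ω-alkenyl Grignard (from 8-bromooct-1-ene or 6-bromohex-1-ene).
4. Make the benzylic bromides from commercial resorcinol-type benzoates by MOM protection, LiAlH₄ reduction, then Appel bromination.
5. No rings are formed; both arenes come from commercial benzoates.

## Route

**Step 1**
Reactants: **1** methyl 3-hydroxy-5-methoxybenzoate
Product: **2** methyl 3-methoxy-5-(methoxymethoxy)benzoate
Conditions: MOMCl, i-Pr₂NEt, CH₂Cl₂, 0 °C → rt, 3 h
Reagents that add atoms: chloromethyl methyl ether (MOMCl), COCCl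
Why: Base-mediated O-alkylation of the phenol gives the acid-labile MOM ether; the ester and OMe are untouched. No stereocentre is formed.

**Step 2**
Reactants: **2**
Product: **3** [3-methoxy-5-(methoxymethoxy)phenyl]methanol
Conditions: LiAlH₄, THF, 0 °C, 1 h
Reagents that add atoms: none (only H is added)
Why: Hydride reduction of the ester to the primary alcohol; the acetal and aryl ether are stable to LiAlH₄.

**Step 3**
Reactants: **3**
Product: **4** 1-(bromomethyl)-3-methoxy-5-(methoxymethoxy)benzene
Conditions: CBr₄, PPh₃, CH₂Cl₂, 0 °C, 30 min; the crude product is used immediately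
Reagents that add atoms: carbon tetrabromide, BrC(Br)(Br)Br
Why: Appel reaction under neutral conditions, so the MOM acetal survives; the electron-rich benzylic bromide is not stored.

**Step 4**
Reactants: **4** + **5** 8-bromooct-1-ene (as its Grignard)
Product: **6** 1-methoxy-3-(methoxymethoxy)-5-(non-8-en-1-yl)benzene
Conditions: (a) **5**, Mg, THF, reflux, to make CH₂=CH(CH₂)₆MgBr; (b) add to **4** with Li₂CuCl₄ (5 mol %), THF, −10 °C → rt
Reagents that add atoms: none (the octenyl chain comes from **5**)
Why: Cu-catalysed Kumada-type sp³–sp³ coupling of a benzylic bromide with an alkyl Grignard; the alkene and acetal are tolerated. This sets the Ar-(CH₂)₇ chain and the terminal alkene for metathesis.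

**Step 5**
Reactants: **7** methyl 3,5-dihydroxybenzoate
Product: **8** methyl 3,5-bis(methoxymethoxy)benzoate
Conditions: MOMCl (2.6 equiv), i-Pr₂NEt, CH₂Cl₂, 0 °C → rt, 4 h
Reagents that add atoms: MOMCl, COCCl
Why: Double O-MOM protection of the phenols, as in step 1.

**Step 6**
Reactants: **8**
Product: **9** [3,5-bis(methoxymethoxy)phenyl]methanol
Conditions: LiAlH₄, THF, 0 °C, 1 h
Reagents that add atoms: none
Why: Ester reduction; the MOM acetals are inert to hydride.

**Step 7**
Reactants: **9**
Product: **10** 1-(bromomethyl)-3,5-bis(methoxymethoxy)benzene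
Conditions: CBr₄, PPh₃, CH₂Cl₂, 0 °C, 30 min; the crude product is used immediately
Reagents that add atoms: CBr₄, BrC(Br)(Br)Br
Why: Appel bromination, as in step 3.

**Step 8**
Reactants: **10** + **11** 6-bromohex-1-ene (as its Grignard)
Product: **12** 1-(hept-6-en-1-yl)-3,5-bis(methoxymethoxy)benzene
Conditions: (a) **11**, Mg, THF, rt → 40 °C; (b) add to **10** with Li₂CuCl₄ (5 mol %), THF, −10 °C → rt
Reagents that add atoms: none (the hexenyl chain comes from **11**)
Why: Same Cu-catalysed Kumada coupling; this sets the Ar′-(CH₂)₅ chain and a terminal alkene. The Grignard is kept cold to limit 5-hexenyl cyclisation.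

**Step 9**
Reactants: **6** (1.0 equiv) + **12** (2.0 equiv)
Product: **13** (E)-1-methoxy-3-(methoxymethoxy)-5-[14-aryl-tetradec-8-enyl chain; full structure in the compound list], the tri-MOM-protected target
Conditions: Grubbs II (5 mol %), 1,4-benzoquinone (10 mol %), CH₂Cl₂, 40 °C, 16 h, under a slow argon sweep to remove ethylene; chromatography on SiO₂, then AgNO₃–SiO₂
Reagents that add atoms: none
Why: Ru-catalysed cross-metathesis between two unhindered type-I terminal alkenes. The excess of **12** favours cross-product over the homodimer of **6**, and the thermodynamically favoured (E)-disubstituted alkene predominates. Benzoquinone suppresses Ru–H alkene isomerisation, and the Z isomer is removed by AgNO₃–silica.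

**Step 10**
Reactants: **13**
Product: **14** target
Conditions: 3 M HCl, MeOH/THF (1:1), 50 °C, 6 h
Reagents that add atoms: none (MOM leaves as CH₂(OMe)₂ or CH₂O; only H is added)
Why: Acid-catalysed hydrolysis of the phenolic MOM acetals. The aryl methyl ether and the isolated (E)-alkene survive, and the alkene geometry set in step 9 is retained.

**Final check (target SMILES vs. route):**
- Target chain: Ar-(CH₂)₇-CH=CH-(CH₂)₅-Ar′. Fragment **6** supplies Ar-(CH₂)₇-CH=, fragment **12** supplies =CH-(CH₂)₅-Ar′, and the chain is 7 + 2 + 5 = 14 carbons.
- Ring 1 carries OMe and OH (OH from the MOM ether of **1**). Ring 2 carries two OH groups.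
- Every atom is accounted for in each step, and the last product is the target.
- No stereocentres exist; the only stereo-element is the (E)-alkene, set in step 9 and not touched afterwards.

## Compound list
1 | methyl 3-hydroxy-5-methoxybenzoate | COC(=O)c1cc(O)cc(OC)c1 | starting material
2 | methyl 3-methoxy-5-(methoxymethoxy)benzoate | COC(=O)c1cc(OC)cc(OCOC)c1 | intermediate
3 | [3-methoxy-5-(methoxymethoxy)phenyl]methanol | COc1cc(CO)cc(OCOC)c1 | intermediate
4 | 1-(bromomethyl)-3-methoxy-5-(methoxymethoxy)benzene | COc1cc(CBr)cc(OCOC)c1 | intermediate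
5 | 8-bromooct-1-ene | C=CCCCCCCBr | starting material
6 | 1-methoxy-3-(methoxymethoxy)-5-(non-8-en-1-yl)benzene | C=CCCCCCCCc1cc(OC)cc(OCOC)c1 | intermediate
7 | methyl 3,5-dihydroxybenzoate | COC(=O)c1cc(O)cc(O)c1 | starting material
8 | methyl 3,5-bis(methoxymethoxy)benzoate | COC(=O)c1cc(OCOC)cc(OCOC)c1 | intermediate
9 | [3,5-bis(methoxymethoxy)phenyl]methanol | OCc1cc(OCOC)cc(OCOC)c1 | intermediate
10 | 1-(bromomethyl)-3,5-bis(methoxymethoxy)benzene | BrCc1cc(OCOC)cc(OCOC)c1 | intermediate
11 | 6-bromohex-1-ene | C=CCCCCBr | starting material
12 | 1-(hept-6-en-1-yl)-3,5-bis(methoxymethoxy)benzene | C=CCCCCCc1cc(OCOC)cc(OCOC)c1 | intermediate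
13 | tri-MOM-protected target | COc1cc(OCOC)cc(CCCCCCC/C=C/CCCCCc2cc(OCOC)cc(OCOC)c2)c1 | intermediate
14 | target | COc1cc(O)cc(CCCCCCC/C=C/CCCCCc2cc(O)cc(O)c2)c1 | target

## Step count
- Total steps: 10 (two parallel 4-step fragment syntheses, then cross-metathesis and deprotection).
- Longest linear sequence: 6 steps (1 → 2 → 3 → 4 → 6 → 13 → 14; the 7 → 12 branch is also 4 steps, giving the same length).

## Three steps most likely to fail
1. **Step 9 (cross-metathesis).** It gives statistical homodimers and an E:Z mixture.
   - Fallback: change the olefination approach to a Julia–Kocienski reaction, coupling the PT-sulfone of the Ar′(CH₂)₆ fragment with the aldehyde Ar-(CH₂)₇-CHO. This gives more than 95:5 E selectivity and no homodimers.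
2. **Steps 3/7 with 4/8 (electron-rich benzylic bromides and Kumada coupling).** The bromides are unstable, and Wurtz homocoupling or Grignard cyclisation can compete.
   - Fallback: use an aryl-bromide B-alkyl Suzuki coupling. Couple 1-bromo-3-methoxy-5-(MOMO)benzene (or the bis-MOM bromoresorcinol) with the 9-BBN adduct of 1,8-nonadiene (or 1,6-heptadiene), with Pd(dppf)Cl₂ and K₃PO₄. This avoids benzylic halides.
3. **Step 10 (MOM removal).** The electron-rich resorcinol rings can be attacked by the MOM oxocarbenium ion (Friedel–Crafts or methylene-bridged by-products), and acid can isomerise the alkene.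
   - Fallback: change the protecting-group strategy to TBS ethers on the phenols, made from the same benzoates with TBSCl and imidazole. The TBS-protected fragments are carried through the same sequence and removed at the end with TBAF/AcOH, which is non-acidic.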